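**Retrosynthetic overview**
1. The free acid comes from its tert-butyl ester by acidolysis in the last step.
2. The only ring, the 1,2-dioxane, closes in one operation from an acyclic ene-β-keto ester. First the C6–O bond forms by Markovnikov H/OO addition of O2 to a 1,1-disubstituted alkene (sets C6). Then the C3–O bond forms by peroxy-hemiketalisation (sets C3).
3. The β-keto ester comes from a C2–C3 crossed Claisen condensation of an α-methyl methyl ester with tert-butyl acetate.
4. The methyl ester comes from a C5–C6 Negishi coupling of a 1-alken-2-yl triflate with the zinc homoenolate of a chiral-pool bromo ester (brings C4).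
5. The triflate comes from a methyl ketone, made by Cu-catalysed asymmetric conjugate addition of Ph(CH2)8MgBr to pent-3-en-2-one (C8–C9 bond, sets C8). The bromide comes from PhMgBr and Br(CH2)8Br.

Assumption: in the two catalyst-controlled steps (2 and 6), the catalyst antipode that gives the drawn configuration is used; both antipodes are accessible.

**Step 1**
Reactants: 1 phenylmagnesium bromide; 2 1,8-dibromooctane
Product: 3 (8-bromooctyl)benzene
Conditions: Li2CuCl4 (3 mol %), THF, 0 °C → rt; 2 in threefold excess, surplus distilled back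
Reagents that add atoms: none
Why: Copper-catalysed (Kochi-type) cross-coupling of an aryl Grignard reagent with a primary alkyl bromide is reliable, and the excess of the symmetrical dibromide holds it at mono-substitution.

**Step 2**
Reactants: 3 (8-bromooctyl)benzene; 4 (E)-pent-3-en-2-one
Product: 7 (4R)-4-methyl-12-phenyldodecan-2-one, via Grignard reagent 5 (not isolated), via magnesium enolate 6 (not isolated)
Conditions: Mg, Et2O; then 4, CuBr·SMe2 (5 mol %), Josiphos-type ferrocenyl diphosphine (6 mol %), t-BuOMe, −75 °C; 1 M HCl work-up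
Reagents that add atoms: magnesium, [Mg] (stays only in intermediates 5 and 6)
Why: Cu(I)/Josiphos-catalysed asymmetric conjugate addition of a primary alkyl Grignard reagent to a linear (E)-enone, in which the ligand sends the alkyl group to the Si face of the β-carbon and so sets the methyl-bearing centre (4R here, C8 of the target backbone).

**Step 3**
Reactants: 7 (4R)-4-methyl-12-phenyldodecan-2-one
Product: 9 (4R)-4-methyl-12-phenyldodec-1-en-2-yl trifluoromethanesulfonate, via kinetic lithium enolate 8 (not isolated)
Conditions: LDA (1.1 equiv), THF, −78 °C; Comins' reagent, −78 → 0 °C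
Reagents that add atoms: Comins' reagent, O=S(=O)(C(F)(F)F)N(c1ccc(Cl)cn1)S(=O)(=O)C(F)(F)F; lithium diisopropylamide, [Li]N(C(C)C)C(C)C (Li stays only in intermediate 8)
Why: Kinetic deprotonation of a methyl ketone goes to the CH3 side (the CH2 side is β-branched), and O-triflation at −78 °C freezes that regiochemistry, with the remote stereocentre untouched.

**Step 4**
Reactants: 9 (4R)-4-methyl-12-phenyldodec-1-en-2-yl trifluoromethanesulfonate; 10 methyl (2S)-3-bromo-2-methylpropanoate
Product: 12 methyl (2R,6R)-2,6-dimethyl-4-methylidene-14-phenyltetradecanoate, via organozinc bromide 11 (not isolated)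
Conditions: 10, Zn dust, LiCl, THF, 40 °C; then 9, PdCl2(dppf) (4 mol %), THF, 45 °C
Reagents that add atoms: zinc, [Zn] (stays only in intermediate 11)
Why: Negishi sp3–sp2 coupling of an ester-stabilised zinc homoenolate with an alkenyl triflate, in which the stereocentre of 10 is not the metallated carbon and is carried over unchanged (the descriptor changes from S to R only through CIP priorities).

**Step 5**
Reactants: 12 methyl (2R,6R)-2,6-dimethyl-4-methylidene-14-phenyltetradecanoate; 13 tert-butyl acetate
Product: 16 tert-butyl (4R,8R)-4,8-dimethyl-6-methylidene-3-oxo-16-phenylhexadecanoate, via lithium acetate-ester enolate 14 (not isolated), via lithium ketoester enolate 15 (not isolated)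
Conditions: 13 (3.5 equiv), LDA (3.5 equiv), THF, −78 °C; add 12, −78 → −30 °C; AcOH quench
Reagents that add atoms: lithium diisopropylamide, [Li]N(C(C)C)C(C)C (Li stays only in intermediates 14 and 15)
Why: Crossed Claisen condensation with the non-self-condensing lithium enolate of tert-butyl acetate, in which the product is deprotonated at C2 at once, and this drives the reaction and shields C4 from enolisation.

**Step 6 (key step)**
Reactants: 16 tert-butyl (4R,8R)-4,8-dimethyl-6-methylidene-3-oxo-16-phenylhexadecanoate
Product: 19 tert-butyl 2-[(3S,4R,6S)-3-hydroxy-4,6-dimethyl-6-[(2R)-2-methyl-10-phenyldecyl]-1,2-dioxan-3-yl]acetate, via silyl peroxide 17 (not isolated), via hydroperoxy ketone 18 (not isolated)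
Conditions: chiral deep-pocket Co(II) salen (trans-cyclohexanediamine backbone, 3,3′-aryl walls; 15 mol %), N-methylimidazole (30 mol %), Et3SiH (2.5 equiv), O2 fed slowly as 2 % O2 in N2, DCE, −10 °C; then Et3N·3HF, MeCN, 0 °C
Reagents that add atoms: dioxygen, O=O; triethylsilane, CC[SiH](CC)CC (Et3Si stays only in intermediate 17)
Why: Proposed new method: a catalyst-controlled version of the Isayama–Mukaiyama hydroperoxysilylation, in which Co(III)–H transfers H• to the =CH2 terminus (a radical manifold is chosen because it ignores the γ-keto group, which would close a five-membered ether onto a C6 cation) and, because O2 is fed more slowly than the imidazole-ligated Co(II) binds it, the planar C6 radical meets millimolar chiral Co(III)–superoxide rather than micromolar free O2 and couples with its terminal oxygen (R• + •OO–CoL* → ROO–CoL*) inside the ligand pocket on the Si face, the face that the two flanking syn methyl groups at C4 and C8 also leave open, which sets 6S; Et3SiH then converts ROO–Co into 17 and regenerates Co–H, fluoride frees 18, and 18 adds to the C3 ketone under thermodynamic control to give the chair with axial (anomeric) OH and equatorial C4-methyl, acetate arm and decyl chain (3S); the closest known reaction types are the stereorandom Co(β-diketonate)2/O2/Et3SiH Markovnikov hydroperoxysilylation followed by peroxy-hemiketalisation, and radical capture by metal-bound peroxide as in Kharasch peroxidation.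

**Step 7**
Reactants: 19 tert-butyl 2-[(3S,4R,6S)-3-hydroxy-4,6-dimethyl-6-[(2R)-2-methyl-10-phenyldecyl]-1,2-dioxan-3-yl]acetate
Product: 20 2-[(3S,4R,6S)-3-hydroxy-4,6-dimethyl-6-[(2R)-2-methyl-10-phenyldecyl]-1,2-dioxan-3-yl]acetic acid (target)
Conditions: TFA–CH2Cl2 1:4, 0 °C, 1–2 h; evaporate cold, wash at pH 4
Reagents that add atoms: none
Why: Acidolysis of the tert-butyl ester by alkyl–oxygen cleavage (E1 loss of isobutene) touches no stereocentre, the fully substituted peroxide carbons tolerate acid, and the hemiketal can only re-equilibrate to the same anomer.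

**Compound list**
1 | phenylmagnesium bromide | Br[Mg]c1ccccc1 | starting material
2 | 1,8-dibromooctane | BrCCCCCCCCBr | starting material
3 | (8-bromooctyl)benzene | BrCCCCCCCCc1ccccc1 | intermediate
4 | (E)-pent-3-en-2-one | C/C=C/C(C)=O | starting material
5 | (8-phenyloctyl)magnesium bromide | Br[Mg]CCCCCCCCc1ccccc1 | intermediate (not isolated)
6 | bromomagnesium enolate of 7 (internal enolate, geometry undefined) | C[C@H](CCCCCCCCc1ccccc1)C=C(C)O[Mg]Br | intermediate (not isolated)
7 | (4R)-4-methyl-12-phenyldodecan-2-one | C[C@H](CCCCCCCCc1ccccc1)CC(C)=O | intermediate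
8 | lithium (4R)-4-methyl-12-phenyldodec-1-en-2-olate | C[C@H](CCCCCCCCc1ccccc1)CC(=C)O[Li] | intermediate (not isolated)
9 | (4R)-4-methyl-12-phenyldodec-1-en-2-yl trifluoromethanesulfonate | C[C@H](CCCCCCCCc1ccccc1)CC(=C)OS(=O)(=O)C(F)(F)F | intermediate
10 | methyl (2S)-3-bromo-2-methylpropanoate | BrC[C@@H](C)C(=O)OC | starting material
11 | [(2S)-3-methoxy-2-methyl-3-oxopropyl]zinc bromide | Br[Zn]C[C@@H](C)C(=O)OC | intermediate (not isolated)
12 | methyl (2R,6R)-2,6-dimethyl-4-methylidene-14-phenyltetradecanoate | C[C@H](CCCCCCCCc1ccccc1)CC(=C)C[C@@H](C)C(=O)OC | intermediate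
13 | tert-butyl acetate | CC(=O)OC(C)(C)C | starting material
14 | lithium enolate of tert-butyl acetate | C=C(O[Li])OC(C)(C)C | intermediate (not isolated)
15 | lithium enolate of 16 | C[C@H](CCCCCCCCc1ccccc1)CC(=C)C[C@@H](C)C(O[Li])=CC(=O)OC(C)(C)C | intermediate (not isolated)
16 | tert-butyl (4R,8R)-4,8-dimethyl-6-methylidene-3-oxo-16-phenylhexadecanoate | C[C@H](CCCCCCCCc1ccccc1)CC(=C)C[C@@H](C)C(=O)CC(=O)OC(C)(C)C | intermediate
17 | tert-butyl (4R,6S,8R)-4,6,8-trimethyl-3-oxo-16-phenyl-6-[(triethylsilyl)peroxy]hexadecanoate | C[C@H](CCCCCCCCc1ccccc1)C[C@@](OO[Si](CC)(CC)CC)(C)C[C@@H](C)C(=O)CC(=O)OC(C)(C)C | intermediate (not isolated)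
18 | tert-butyl (4R,6S,8R)-6-hydroperoxy-4,6,8-trimethyl-3-oxo-16-phenylhexadecanoate | C[C@H](CCCCCCCCc1ccccc1)C[C@@](OO)(C)C[C@@H](C)C(=O)CC(=O)OC(C)(C)C | intermediate (not isolated)
19 | tert-butyl 2-[(3S,4R,6S)-3-hydroxy-4,6-dimethyl-6-[(2R)-2-methyl-10-phenyldecyl]-1,2-dioxan-3-yl]acetate | C[C@H](CCCCCCCCc1ccccc1)C[C@@]1(C)C[C@@H](C)[C@](O)(CC(=O)OC(C)(C)C)OO1 | intermediate
20 | 2-[(3S,4R,6S)-3-hydroxy-4,6-dimethyl-6-[(2R)-2-methyl-10-phenyldecyl]-1,2-dioxan-3-yl]acetic acid | C[C@H](CCCCCCCCc1ccccc1)C[C@@]1(C)C[C@@H](C)[C@](O)(CC(=O)O)OO1 | target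

**Total step count:** 7. **Longest linear sequence:** 7 (steps 1 to 7; 4, 10 and 13 enter as purchased).

**Three steps most likely to fail**

(i) Step 6, the proposed new step.
- Risk: the C6 radical may still be caught by free O2, or may couple with the cobalt superoxide without facial bias. In that case 19 forms but with a diastereomer ratio near 1:1.
- Risk: oxygen starvation invites Co–H alkene isomerisation or hydrogenation.
- Fallback (known chemistry, from 16 back to 19): give up catalyst control and resolve instead. The standard stereorandom hydroperoxysilylation (Co(thd)2 10 mol %, O2 balloon, Et3SiH, DCE, rt) gives the triethylsilyl peroxide as a C6-epimer pair F1, which is isolated. Et3N·3HF frees the hydroperoxy ketone epimer pair F2, which closes spontaneously. Silica chromatography then separates 19 from the 6-epi-dioxanol F3 (trans- versus cis-4,6-dimethyl ring diastereomers). The route is rejoined at 19 at the cost of about half the material.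

(ii) Step 5.
- Risk: the excess ester enolate may epimerise the α-centre of 12 before it adds, or may add sluggishly to the α-branched ester.
- Fallback (from 12 back to 16): saponify 12 (LiOH, THF–H2O, rt) to the carboxylic acid F4. Activate it with carbonyldiimidazole to the acyl imidazolide F5. Treat this with the magnesium salt of mono-tert-butyl malonate (MgCl2, Et3N, MeCN, rt; Masamune–Brooks decarboxylative Claisen), which gives 16 under essentially neutral conditions.

(iii) Step 7.
- Risk: TFA may ionise the hemiketal (peroxycarbenium ion, then dehydration to an enol peroxide) or trigger Hock-type cleavage.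
- Risk: the product is a masked β-keto acid that decarboxylates whenever the ring opens.
- Fallback (from 12 to 20): change the ester. Crossed Claisen condensation of 12 with the lithium enolate of 2-(trimethylsilyl)ethyl acetate gives the TMSE β-keto ester F6. Peroxidation as in step 6 (or its fallback) leads through the silyl peroxide F7 and the hydroperoxy ketone F8 to the TMSE dioxanol F9. TBAF buffered with AcOH (THF, 0 °C) then removes the ester by fluoride-induced fragmentation and, after a pH 4 wash, gives 20 without any strong acid.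

**Further compounds**
F1 | step 6 | tert-butyl (4R,6RS,8R)-4,6,8-trimethyl-3-oxo-16-phenyl-6-[(triethylsilyl)peroxy]hexadecanoate | C[C@H](CCCCCCCCc1ccccc1)CC(C)(OO[Si](CC)(CC)CC)C[C@@H](C)C(=O)CC(=O)OC(C)(C)C
F2 | step 6 | tert-butyl (4R,6RS,8R)-6-hydroperoxy-4,6,8-trimethyl-3-oxo-16-phenylhexadecanoate | C[C@H](CCCCCCCCc1ccccc1)CC(C)(OO)C[C@@H](C)C(=O)CC(=O)OC(C)(C)C
F3 | step 6 | tert-butyl 2-[(3S,4R,6R)-3-hydroxy-4,6-dimethyl-6-[(2R)-2-methyl-10-phenyldecyl]-1,2-dioxan-3-yl]acetate | C[C@H](CCCCCCCCc1ccccc1)C[C@]1(C)C[C@@H](C)[C@](O)(CC(=O)OC(C)(C)C)OO1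
F4 | step 5 | (2R,6R)-2,6-dimethyl-4-methylidene-14-phenyltetradecanoic acid | C[C@H](CCCCCCCCc1ccccc1)CC(=C)C[C@@H](C)C(=O)O
F5 | step 5 | 1-[(2R,6R)-2,6-dimethyl-4-methylidene-14-phenyltetradecanoyl]imidazole | C[C@H](CCCCCCCCc1ccccc1)CC(=C)C[C@@H](C)C(=O)n1ccnc1
F6 | step 7 | 2-(trimethylsilyl)ethyl (4R,8R)-4,8-dimethyl-6-methylidene-3-oxo-16-phenylhexadecanoate | C[C@H](CCCCCCCCc1ccccc1)CC(=C)C[C@@H](C)C(=O)CC(=O)OCC[Si](C)(C)C
F7 | step 7 | 2-(trimethylsilyl)ethyl (4R,6S,8R)-4,6,8-trimethyl-3-oxo-16-phenyl-6-[(triethylsilyl)peroxy]hexadecanoate | C[C@H](CCCCCCCCc1ccccc1)C[C@@](OO[Si](CC)(CC)CC)(C)C[C@@H](C)C(=O)CC(=O)OCC[Si](C)(C)C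
F8 | step 7 | 2-(trimethylsilyl)ethyl (4R,6S,8R)-6-hydroperoxy-4,6,8-trimethyl-3-oxo-16-phenylhexadecanoate | C[C@H](CCCCCCCCc1ccccc1)C[C@@](OO)(C)C[C@@H](C)C(=O)CC(=O)OCC[Si](C)(C)C
F9 | step 7 | 2-(trimethylsilyl)ethyl 2-[(3S,4R,6S)-3-hydroxy-4,6-dimethyl-6-[(2R)-2-methyl-10-phenyldecyl]-1,2-dioxan-3-yl]acetate | C[C@H](CCCCCCCCc1ccccc1)C[C@@]1(C)C[C@@H](C)[C@](O)(CC(=O)OCC[Si](C)(C)C)OO1
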